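## Analysis of the target

Isocryptomerin (22) is made of two 2-aryl-4H-chromen-4-one units joined by a diaryl ether. The oxygen on C6 of a 5-hydroxy-7-methoxy-2-(4-hydroxyphenyl)chromone (the methoxyflavone unit) is bonded to C4' of the 2-aryl ring of a 5,7-dihydroxychromone (the dihydroxyflavone unit). There is no stereocentre, so every problem is one of regiochemistry and of telling oxygen functions apart. The sensitive groups are four phenols (two of them chelated to a C4 carbonyl), one methyl ether that must survive to the end, and two 4-pyranone rings that open with hard nucleophiles and can be over-reduced. The difficulty sits in ring A of the methoxyflavone unit, which is hexasubstituted (C4a acyl, C5 OH, C6 OAr, C7 OMe, C8 H, C8a O) with three contiguous, different oxygen substituents. The ether oxygen on C6 is flanked by two oxygen-bearing carbons, so a late C–O coupling there is hindered, and O5 and O7 would have to be differentiated if they started as the same group. The strategy rests on reading C5–C6–C7–C8 of this ring as the four-carbon chain of an acetoacetate: ester carbon = C5, aryloxy-bearing C2 = C6, enol-ether carbon = C7, methyl carbon = C8. The ether bond can then be made by SN2 at an sp3 carbon, and ring A is annulated onto the C2=C3 bond of a 4-pyranone that already is ring C and carries ring B.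

## Retrosynthetic reasoning

**22 ⇒ 21.** The last operation should only unmask phenols. The 4'-OH of the methoxyflavone unit and the 5-OH and 7-OH of the dihydroxyflavone unit are carried as benzyl ethers in biflavone 21. One hydrogenolysis then gives 22 and leaves the methyl ether and the diaryl ether alone. The chelated 5-OH of the methoxyflavone unit stays free from the moment it is formed.

**21 ⇒ 15 + 19.** The bond between C2 of the dihydroxyflavone unit and its aryl ring is cut. This leaves the crowded ring A and its ether untouched and gives a simple partner, 5,7-bis(benzyloxy)chromone 19. Cutting the C6–O ether bond instead would demand a C–O coupling between two ortho oxygen substituents. Forward, the aryl group of boronate 15 must be transferred to palladium and added to C2 of 19 to give flavanone 20, which is then dehydrogenated. Boronate 15 comes from aryl bromide 14, so the hard half only has to carry a bromine atom through the annulation.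

**14 ⇒ 6 + 11.** Ring A of 14 is cut at C8–C8a and C4a–C5. This removes C5–C8 with all three oxygen substituents as diene 11 and leaves sulfinylpyranone 6, which already holds ring B, ring C and the C4 carbonyl. The cut is made here because it places the ester-level carbon of 11 at C5 (hence OH), the aryloxy carbon at C6 and the enol-ether carbon at C7 (hence OMe), so the 5-OH/6-OAr/7-OMe pattern arises without a differentiation step. Forward, the CH2 terminus of 11 must bond to C2 of 6 and the ketene-acetal carbon to C3. The sulfinyl group on C3 activates C2=C3 and then leaves as a sulfenic acid, and the mixed methyl silyl ketal collapses to the phenol.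

**11 ⇒ 10 ⇒ 9 ⇒ 7 + 8.** Diene 11 is the O-silylated dienolate of enoate 10, which is the methyl enol ether of β-keto ester 9. In 9 the O–C2 bond is cut to 4-bromophenol 7 and chloro keto ester 8. The hindered ether of the target is thus made as a plain phenoxide alkylation on an activated sp3 carbon.

**6 ⇒ 5 ⇒ 2 + 3, and 2 ⇒ 1.** Sulfoxide 6 comes from sulfide 5 by S-oxidation. Pyranone 5 is opened at O1–C2 to enaminodiketone 4, and 4 is cut at the future C5–C6 bond into enaminone 2 and ester 3 (a crossed Claisen condensation). Enaminone 2 comes from ketone 1 by aminomethylenation at the CH2 between sulfur and the carbonyl. The sulfur substituent is therefore in place before the ring exists, and no C–H functionalisation of a pyranone is needed.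

**19 ⇒ 17 ⇒ 16.** Chromone 19 is opened at O1–C2 to enaminone 18, the one-carbon homologue of acetophenone 17. Acetophenone 17 is the bis-benzyl ether of triol 16, with the chelated hydroxyl left free as the ring-closing nucleophile.

## Alternatives that were turned down

**Alternative 1:** The pyranone of the dihydroxyflavone unit is disconnected at O1–C8a and C4–C4a. This leads back to arylpropiolic acid A2, which carries the complete methoxyflavone unit, and silylaryl triflate A3 as the source of a 3,5-dibenzyloxy-substituted aryne.
- Forward key step: the aryne inserts into the C–O bond of the acid of A2, and the insertion product closes by oxa-Michael addition (O1–C2) to give A1.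
- For it: the aryne polarisation favours oxygen attack meta to the alkoxy group, which gives the 5,7-pattern. The second pyranone is formed directly at the flavone oxidation level, without palladium and without a dehydrogenation; on this point it is stronger than the chosen route.
- Against it: it does not address the real problem, since A2 already needs the hexasubstituted ring A with its hindered ether. A1 carries both O5 and O7 of that ring as methyl ethers, so a chelation-controlled 5-O-demethylation must follow in the presence of benzyl ethers. The aryne can also react with the alkyne (ene or [2+2] paths), the closure can go 5-exo instead of 6-endo, and A3 needs several steps.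
- Comparison: the chosen route offers the 5-OH/6-OAr/7-OMe pattern set directly, and it spends its risk on the bond set that is hard to make otherwise.

**Alternative 2:** Both flavones are disconnected at C2–C3 through their 1,3-diketones, back to bis(aryl ester) A5 built on a diaryl ether linchpin.
- Forward key step: an alkoxide base induces two intramolecular acyl transfers (Baker–Venkataraman) to give bis(1,3-diketone) A4. Acid cyclodehydration then closes both pyranones.
- For it: this is the most classical flavone chemistry, each transfer is intramolecular, and two units are advanced at once. In precedent it is clearly stronger than the chosen route.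
- Against it: the hindered ether is only moved into the linchpin, which needs a C–O coupling onto a phenol flanked by two methoxy groups on a fully substituted acetophenone. The two esters are different and must be installed one after the other. O5 and O7 are again both methyl ethers, so a selective 5-O-demethylation is needed after cyclisation.
- Comparison: counting the linchpin, it is longer than the chosen route and carries more protecting-group operations. The chosen route offers the ether made by SN2 at sp3 carbon and the O5/O7 differentiation built into the diene.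

**Alternative 3:** Ring A of the dihydroxyflavone unit is disconnected at C4a–C5, back to pyranone keto ester A7.
- Forward key step: a magnesium alkoxide deprotonates the side chain of A7, the vinylogous enolate reacts through pyranone C3 with the ester carbon (Claisen closure), and the ring enolises to the 5,7-dihydroxy arene A6.
- For it: it is biomimetic and delivers the dihydroxy ring without protecting groups; on that unit it is as economical as, or better than, the chosen route.
- Against it: it spends a demanding ring construction on the easy ring, while the hard methoxyflavone unit must still be made by other means and still carries a 5-OMe group to be cleaved selectively. A7 is a sensitive poly-β-carbonyl compound in which aldol closure and alkoxide opening of the pyranone compete with the Claisen closure. Its side chain must be assembled late on an elaborate substrate.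
- Comparison: the chosen route attaches the easy unit by a convergent coupling and applies the annulation to the ring that needs it.

Key step: step 7

Remark: sulfoxide 6, keto ester 9 and the transient intermediates 12, 13 and 20 are racemic. The target has no stereocentre, so this is without consequence. LiN(i-Pr)2 is taken as a commercial solution.

## Route

**Step 1**
Reactants: 1 1-(phenylthio)propan-2-one
Product: 2 (Z)-4-(dimethylamino)-3-(phenylthio)but-3-en-2-one
Conditions: Me2NCH(OMe)2 (1.1 equiv), PhMe, 90 °C
Reagents that add atoms: N,N-dimethylformamide dimethyl acetal, COC(OC)N(C)C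
Why: Aminomethylenation with an amide acetal; the CH2 flanked by the ketone and sulfur is the most acidic position and condenses in preference to the methyl group, giving the push–pull enaminone (geometry of no consequence).

**Step 2**
Reactants: 2 (Z)-4-(dimethylamino)-3-(phenylthio)but-3-en-2-one; 3 methyl 4-(benzyloxy)benzoate
Product: 5 6-[4-(benzyloxy)phenyl]-3-(phenylthio)-4H-pyran-4-one, via enaminodiketone 4 (not isolated)
Conditions: LiN(SiMe3)2 (2.3 equiv), THF, −78 °C to rt; then CF3CO2H, CH2Cl2, rt
Reagents that add atoms: none
Why: The methyl group of 2 is its only enolisable position, so its lithium enolate undergoes a crossed Claisen condensation with the non-enolisable ester 3, and the excess base stores 4 as its diketonate. Acid then lets the enol oxygen add to the enaminone carbon and expel dimethylamine (addition–elimination), which closes the 4-pyranone.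

**Step 3**
Reactants: 5 6-[4-(benzyloxy)phenyl]-3-(phenylthio)-4H-pyran-4-one
Product: 6 racemic 6-[4-(benzyloxy)phenyl]-3-(phenylsulfinyl)-4H-pyran-4-one
Conditions: mCPBA (1.0 equiv), CH2Cl2, −40 to 0 °C
Reagents that add atoms: 3-chloroperoxybenzoic acid, OOC(=O)c1cccc(Cl)c1
Why: Chemoselective S-oxidation of an aryl vinyl sulfide by one equivalent of peracid; the electron-poor pyranone double bonds and the benzyl ether are inert, and the racemic sulfur stereocentre is removed again in step 7.

**Step 4**
Reactants: 7 4-bromophenol; 8 methyl 2-chloro-3-oxobutanoate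
Product: 9 racemic methyl 2-(4-bromophenoxy)-3-oxobutanoate
Conditions: K2CO3, acetone, 56 °C
Reagents that add atoms: none
Why: Williamson-type SN2 displacement of the activated α-chloride by the phenoxide; this makes the future hindered diaryl ether bond at an sp3 carbon, and the labile C2 stereocentre disappears in step 5.

**Step 5**
Reactants: 9 racemic methyl 2-(4-bromophenoxy)-3-oxobutanoate
Product: 10 methyl 2-(4-bromophenoxy)-3-methoxybut-2-enoate (E/Z mixture)
Conditions: HC(OMe)3, H2SO4 (cat.), rt; then 100 °C with removal of volatiles
Reagents that add atoms: trimethyl orthoformate, COC(OC)OC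
Why: Acid-catalysed ketalisation by the orthoester followed by loss of methanol gives the conjugated β-methoxy enoate, the usual entry to 3-methoxycrotonates. The double-bond geometry is irrelevant because this bond becomes the central single bond of the diene.

**Step 6**
Reactants: 10 methyl 2-(4-bromophenoxy)-3-methoxybut-2-enoate
Product: 11 2-(4-bromophenoxy)-1,3-dimethoxy-1-(trimethylsilyloxy)buta-1,3-diene (geometric mixture at C1=C2)
Conditions: LiN(i-Pr)2 (1.1 equiv), THF, −78 °C; Me3SiCl, −78 °C to rt; used crude
Reagents that add atoms: chlorotrimethylsilane, C[Si](C)(C)Cl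
Why: Kinetic γ-deprotonation of the β-methoxy enoate gives the vinylogous ester enolate, which is silylated on oxygen to the vinylketene acetal; at −78 °C the aryl bromide is not touched by the amide base.

**Step 7**
Reactants: 6 racemic 6-[4-(benzyloxy)phenyl]-3-(phenylsulfinyl)-4H-pyran-4-one; 11 2-(4-bromophenoxy)-1,3-dimethoxy-1-(trimethylsilyloxy)buta-1,3-diene
Product: 14 2-[4-(benzyloxy)phenyl]-6-(4-bromophenoxy)-5-hydroxy-7-methoxy-4H-chromen-4-one, via cis-fused sulfinyl cycloadduct 12 (not isolated), via 5-methoxy-5-silyloxy-5,8-dihydrochromenone 13 (not isolated)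
Conditions: 11 (2.5 equiv), PhMe, rt to 80 °C; then 1 M HCl, THF, rt
Reagents that add atoms: none
Why: Proposed new method: the electron-rich vinylketene acetal 11 should add to the C2=C3 bond of 6, which is activated by both the ketone and the sulfinyl group, either by an asynchronous [4+2] cycloaddition or by Mukaiyama–Michael addition followed by 6-exo Claisen-type closure of the sulfinyl-stabilised enolate onto the silyloxocarbenium carbon; both paths give 12 with the new bonds C8–C8a and C4a–C5, so ring A closes by intermolecular [4+2] annulation. The closest known reaction type is the cycloaddition of 1,3-dimethoxy-1-silyloxybutadienes with sulfinyl- or halo-quinones and activated enones, which gives 1-hydroxy-3-methoxyarenes after elimination. Regioselectivity is the selectivity the step needs: the largest HOMO coefficient of 11 lies on its unsubstituted CH2 terminus and the largest LUMO coefficient of 6 on the unsubstituted C2 (β to the carbonyl), so the ester-level carbon bonds to C3 and the product has OH at C5, the aryloxy group at C6 and OMe at C7. Chemoselectivity between the two pyranone double bonds follows from the sulfinyl group, which activates only C2=C3, whereas C5=C6 is trisubstituted and conjugated with the aryl ring. Suprafacial addition sets 8a-H and the 4a-sulfinyl group cis, which is what the thermal syn elimination of benzenesulfenic acid requires, and warming should give 13. Dilute acid then cleaves the O–Si bond, the hemiketal loses methanol to unveil the C5 ketone, and enolisation through C8–H gives the hydrogen-bonded phenol as the aromatic sink. The transient stereocentres at C4a, C5, C8a and sulfur are all destroyed, so no stereocontrol is required.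

**Step 8**
Reactants: 14 2-[4-(benzyloxy)phenyl]-6-(4-bromophenoxy)-5-hydroxy-7-methoxy-4H-chromen-4-one
Product: 15 2-[4-(benzyloxy)phenyl]-5-hydroxy-7-methoxy-6-[4-(4,4,5,5-tetramethyl-1,3,2-dioxaborolan-2-yl)phenoxy]-4H-chromen-4-one
Conditions: B2pin2, PdCl2(dppf) (cat.), KOAc, 1,4-dioxane, 90 °C
Reagents that add atoms: bis(pinacolato)diboron, CC1(C)OB(OC1(C)C)B1OC(C)(C)C(C)(C)O1
Why: Miyaura borylation: zerovalent palladium inserts into the C–Br bond, acetate-assisted transmetalation with the diboron reagent and reductive elimination follow; the chelated phenol, the benzyl ether and the flavone tolerate these weakly basic conditions.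

**Step 9**
Reactants: 16 1-(2,4,6-trihydroxyphenyl)ethan-1-one
Product: 17 1-[2,4-bis(benzyloxy)-6-hydroxyphenyl]ethan-1-one
Conditions: BnBr (2.1 equiv), K2CO3, DMF, 60 °C
Reagents that add atoms: benzyl bromide, BrCc1ccccc1
Why: Williamson etherification; the para-hydroxyl and one of the two equivalent ortho-hydroxyls are alkylated, after which the last hydroxyl is held in a hydrogen bond to the acetyl group and resists alkylation; it is the ring-closing nucleophile of step 10.

**Step 10**
Reactants: 17 1-[2,4-bis(benzyloxy)-6-hydroxyphenyl]ethan-1-one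
Product: 19 5,7-bis(benzyloxy)-4H-chromen-4-one, via aryl enaminone 18 (not isolated)
Conditions: Me2NCH(OMe)2, PhMe, 100 °C; then conc. HCl, CH2Cl2, 40 °C
Reagents that add atoms: N,N-dimethylformamide dimethyl acetal, COC(OC)N(C)C
Why: The acetyl methyl group condenses with the amide acetal to the enaminone, and acid then promotes addition of the phenol to the β-carbon and loss of dimethylamine (6-endo addition–elimination), the standard chromone synthesis from 2-hydroxyacetophenones.

**Step 11**
Reactants: 15 2-[4-(benzyloxy)phenyl]-5-hydroxy-7-methoxy-6-[4-(4,4,5,5-tetramethyl-1,3,2-dioxaborolan-2-yl)phenoxy]-4H-chromen-4-one; 19 5,7-bis(benzyloxy)-4H-chromen-4-one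
Product: 21 5,7-bis(benzyloxy)-2-[4-({2-[4-(benzyloxy)phenyl]-5-hydroxy-7-methoxy-4-oxo-4H-chromen-6-yl}oxy)phenyl]-4H-chromen-4-one, via racemic flavanone 20 (not isolated)
Conditions: Pd(OCOCF3)2 (10 mol %), 2,2'-bipyridine (12 mol %), AcOH–THF–H2O, 60 °C; then DDQ, 1,4-dioxane, 90 °C
Reagents that add atoms: none
Why: Bipyridine-ligated divalent palladium takes the aryl group from boron, adds it to C2 of chromone 19 (conjugate addition) and is released from the palladium enolate by protonolysis without change of oxidation state, giving flavanone 20; DDQ then dehydrogenates C2–C3 to the flavone. The 2,2-disubstituted enone of the first flavone unit is too hindered to compete as acceptor.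

**Step 12**
Reactants: 21 5,7-bis(benzyloxy)-2-[4-({2-[4-(benzyloxy)phenyl]-5-hydroxy-7-methoxy-4-oxo-4H-chromen-6-yl}oxy)phenyl]-4H-chromen-4-one
Product: 22 isocryptomerin, 5,7-dihydroxy-2-(4-{[5-hydroxy-2-(4-hydroxyphenyl)-7-methoxy-4-oxo-4H-chromen-6-yl]oxy}phenyl)-4H-chromen-4-one
Conditions: H2 (1 atm), Pd/C, THF–MeOH, rt
Reagents that add atoms: none
Why: Hydrogenolysis of the three aryl benzyl ethers over palladium; the methyl ether, the diaryl ether and the conjugated pyranone double bonds should be retained at atmospheric pressure and room temperature.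

## Compound list

1 | 1-(phenylthio)propan-2-one | CC(=O)CSc1ccccc1 | starting material
2 | (Z)-4-(dimethylamino)-3-(phenylthio)but-3-en-2-one | CC(=O)/C(Sc1ccccc1)=C/N(C)C | intermediate
3 | methyl 4-(benzyloxy)benzoate | COC(=O)c1ccc(OCc2ccccc2)cc1 | starting material
4 | 1-[4-(benzyloxy)phenyl]-5-(dimethylamino)-4-(phenylthio)pent-4-ene-1,3-dione (formed in the flask, not isolated) | CN(C)/C=C(Sc1ccccc1)/C(=O)CC(=O)c1ccc(OCc2ccccc2)cc1 | intermediate
5 | 6-[4-(benzyloxy)phenyl]-3-(phenylthio)-4H-pyran-4-one | O=c1cc(-c2ccc(OCc3ccccc3)cc2)occ1Sc1ccccc1 | intermediate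
6 | 6-[4-(benzyloxy)phenyl]-3-(phenylsulfinyl)-4H-pyran-4-one, racemic at sulfur | O=c1cc(-c2ccc(OCc3ccccc3)cc2)occ1S(=O)c1ccccc1 | intermediate
7 | 4-bromophenol | Oc1ccc(Br)cc1 | starting material
8 | methyl 2-chloro-3-oxobutanoate, racemic | COC(=O)C(Cl)C(C)=O | starting material
9 | methyl 2-(4-bromophenoxy)-3-oxobutanoate, racemic | COC(=O)C(Oc1ccc(Br)cc1)C(C)=O | intermediate
10 | methyl 2-(4-bromophenoxy)-3-methoxybut-2-enoate, E/Z mixture | COC(=O)C(Oc1ccc(Br)cc1)=C(C)OC | intermediate
11 | 2-(4-bromophenoxy)-1,3-dimethoxy-1-(trimethylsilyloxy)buta-1,3-diene, geometric mixture at C1=C2 | C=C(OC)C(Oc1ccc(Br)cc1)=C(OC)O[Si](C)(C)C | intermediate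
12 | 2-[4-(benzyloxy)phenyl]-6-(4-bromophenoxy)-5,7-dimethoxy-4a-(phenylsulfinyl)-5-(trimethylsilyloxy)-4a,5,8,8a-tetrahydro-4H-chromen-4-one; racemic, 8a-H cis to the 4a-sulfinyl group (relative configuration shown), epimers at C5 and sulfur (formed in the flask, not isolated) | O=C1C=C(c2ccc(OCc3ccccc3)cc2)O[C@H]2CC(OC)=C(Oc3ccc(Br)cc3)C(OC)(O[Si](C)(C)C)[C@@]12S(=O)c1ccccc1 | intermediate
13 | 2-[4-(benzyloxy)phenyl]-6-(4-bromophenoxy)-5,7-dimethoxy-5-(trimethylsilyloxy)-5,8-dihydro-4H-chromen-4-one, racemic at C5 (formed in the flask, not isolated) | O=c1cc(-c2ccc(OCc3ccccc3)cc2)oc2c1C(OC)(O[Si](C)(C)C)C(Oc1ccc(Br)cc1)=C(OC)C2 | intermediate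
14 | 2-[4-(benzyloxy)phenyl]-6-(4-bromophenoxy)-5-hydroxy-7-methoxy-4H-chromen-4-one | COc1cc2oc(-c3ccc(OCc4ccccc4)cc3)cc(=O)c2c(O)c1Oc1ccc(Br)cc1 | intermediate
15 | 2-[4-(benzyloxy)phenyl]-5-hydroxy-7-methoxy-6-[4-(4,4,5,5-tetramethyl-1,3,2-dioxaborolan-2-yl)phenoxy]-4H-chromen-4-one | COc1cc2oc(-c3ccc(OCc4ccccc4)cc3)cc(=O)c2c(O)c1Oc1ccc(B2OC(C)(C)C(C)(C)O2)cc1 | intermediate
16 | 1-(2,4,6-trihydroxyphenyl)ethan-1-one | CC(=O)c1c(O)cc(O)cc1O | starting material
17 | 1-[2,4-bis(benzyloxy)-6-hydroxyphenyl]ethan-1-one | CC(=O)c1c(O)cc(OCc2ccccc2)cc1OCc1ccccc1 | intermediate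
18 | (E)-1-[2,4-bis(benzyloxy)-6-hydroxyphenyl]-3-(dimethylamino)prop-2-en-1-one (formed in the flask, not isolated) | CN(C)/C=C/C(=O)c1c(O)cc(OCc2ccccc2)cc1OCc1ccccc1 | intermediate
19 | 5,7-bis(benzyloxy)-4H-chromen-4-one | O=c1ccoc2cc(OCc3ccccc3)cc(OCc3ccccc3)c12 | intermediate
20 | 5,7-bis(benzyloxy)-2-[4-({2-[4-(benzyloxy)phenyl]-5-hydroxy-7-methoxy-4-oxo-4H-chromen-6-yl}oxy)phenyl]chroman-4-one, racemic at C2 of the chromanone (formed in the flask, not isolated) | COc1cc2oc(-c3ccc(OCc4ccccc4)cc3)cc(=O)c2c(O)c1Oc1ccc(C2CC(=O)c3c(OCc4ccccc4)cc(OCc4ccccc4)cc3O2)cc1 | intermediate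
21 | 5,7-bis(benzyloxy)-2-[4-({2-[4-(benzyloxy)phenyl]-5-hydroxy-7-methoxy-4-oxo-4H-chromen-6-yl}oxy)phenyl]-4H-chromen-4-one | COc1cc2oc(-c3ccc(OCc4ccccc4)cc3)cc(=O)c2c(O)c1Oc1ccc(-c2cc(=O)c3c(OCc4ccccc4)cc(OCc4ccccc4)cc3o2)cc1 | intermediate
22 | isocryptomerin | COc1cc2oc(-c3ccc(O)cc3)cc(=O)c2c(O)c1Oc1ccc(-c2cc(=O)c3c(O)cc(O)cc3o2)cc1 | target

## Step count and least certain steps

Total step count: 12. Longest linear sequence: 7 steps (1, 2, 3, 7, 8, 11, 12; the diene branch 4, 5, 6 is equally long up to step 7).

**Step 7 (key step).** Three processes can defeat it.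
- Hydrolysis or desilylation of the diene may outrun its addition, because the pyranone is a weaker acceptor than a quinone.
- If bond formation is stepwise, the enolate formed after the first C–C bond may open the pyranone by β-elimination of the ring oxygen instead of closing ring A.
- The ketal may collapse by loss of silanol rather than methanol, which would leave O5 methylated.

The fallback uses only known reaction types, sets out from ester 3 and phenol 7, and returns at 14. The polylithiated form of purchased 2',6'-dihydroxy-4'-methoxyacetophenone F1 (LiN(SiMe3)2, THF) is condensed with 3 to give 1-[4-(benzyloxy)phenyl]-3-(2,6-dihydroxy-4-methoxyphenyl)propane-1,3-dione F2. Cyclodehydration (H2SO4 cat., AcOH) gives 4'-benzyloxy-5-hydroxy-7-methoxyflavone F3. Electrophilic iodination ortho to the chelated phenol (benzyltrimethylammonium dichloroiodate, CaCO3, CH2Cl2–MeOH) gives 4'-benzyloxy-5-hydroxy-6-iodo-7-methoxyflavone F4. An Ullmann-type ether coupling of F4 with 7 (CuI, N,N-dimethylglycine, Cs2CO3, 1,4-dioxane, 100 °C), in which the C–I bond reacts before the C–Br bond, gives 14. The price is the hindered C–O coupling and the C6/C8 selectivity of iodination that the main route avoids.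

**Step 11.** Transmetalation of the pinacol boronate to divalent palladium may be slow, so protodeboronation can compete. The 5-hydroxy-4-keto chelate of 15 may sequester the catalyst. The DDQ stage may stall or attack benzylic positions.

The fallback sets out from 14 and 19 and returns at 22, bypassing steps 8 and 11. Bromide 14 is benzylated at the chelated hydroxyl (BnBr, K2CO3, DMF, 80 °C) to 5-(benzyloxy)-2-[4-(benzyloxy)phenyl]-6-(4-bromophenoxy)-7-methoxy-4H-chromen-4-one F5. Chromone 19 is zincated at C2 with TMP2Zn·2MgCl2·2LiCl to bis[5,7-bis(benzyloxy)-4-oxo-4H-chromen-2-yl]zinc F6. Negishi coupling of F6 with F5 (Pd(OAc)2, SPhos, THF, 50 °C) gives the tetrabenzyl biflavone 5,7-bis(benzyloxy)-2-[4-({5-(benzyloxy)-2-[4-(benzyloxy)phenyl]-7-methoxy-4-oxo-4H-chromen-6-yl}oxy)phenyl]-4H-chromen-4-one F7, which is hydrogenolysed as in step 12 to 22. This forms the aryl–C2 bond directly at the flavone oxidation level.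

**Step 6.** Clean formation of the dienolate may fail through competing proton abstraction next to bromine, through attack of the base or of the dienolate on an ester, or through C-silylation. The ketene acetal may also hydrolyse back to the enoate during handling.

The fallback sets out from 9 and 6 and returns at 14; it needs neither step 5 nor an amide base. Keto ester 9 is bis-silylated by soft enolisation (Et3N, Me3SiOSO2CF3, Et2O, 0 °C) to 2-(4-bromophenoxy)-1-methoxy-1,3-bis(trimethylsilyloxy)buta-1,3-diene F8. Annulation of F8 with 6 under the conditions of step 7 would give 2-[4-(benzyloxy)phenyl]-6-(4-bromophenoxy)-5,7-dihydroxy-4H-chromen-4-one F9. The more acidic, non-chelated 7-OH of F9 is then methylated selectively (MeI, K2CO3, acetone) to give 14.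

**Step 12.** The C2=C3 bonds of the two pyranones may be over-reduced, or the reaction may stall because the polyphenolic products are poorly soluble and adsorb on the catalyst.

The fallback sets out from 21 and returns at 22 and replaces reductive cleavage by Lewis-acid cleavage: BCl3 with pentamethylbenzene as cation scavenger, CH2Cl2, −78 °C. At this temperature the non-chelated 7-OMe group and the diaryl ether should not be cleaved. No new compound is made (F0).

## Further compounds

F1 | step 7 | 2',6'-dihydroxy-4'-methoxyacetophenone (purchased) | CC(=O)c1c(O)cc(OC)cc1O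
F2 | step 7 | 1-[4-(benzyloxy)phenyl]-3-(2,6-dihydroxy-4-methoxyphenyl)propane-1,3-dione | COc1cc(O)c(C(=O)CC(=O)c2ccc(OCc3ccccc3)cc2)c(O)c1
F3 | step 7 | 4'-benzyloxy-5-hydroxy-7-methoxyflavone | COc1cc(O)c2c(=O)cc(-c3ccc(OCc4ccccc4)cc3)oc2c1
F4 | step 7 | 4'-benzyloxy-5-hydroxy-6-iodo-7-methoxyflavone | COc1cc2oc(-c3ccc(OCc4ccccc4)cc3)cc(=O)c2c(O)c1I
F5 | step 11 | 5-(benzyloxy)-2-[4-(benzyloxy)phenyl]-6-(4-bromophenoxy)-7-methoxy-4H-chromen-4-one | COc1cc2oc(-c3ccc(OCc4ccccc4)cc3)cc(=O)c2c(OCc2ccccc2)c1Oc1ccc(Br)cc1
F6 | step 11 | bis[5,7-bis(benzyloxy)-4-oxo-4H-chromen-2-yl]zinc | O=c1cc([Zn]c2cc(=O)c3c(OCc4ccccc4)cc(OCc4ccccc4)cc3o2)oc2cc(OCc3ccccc3)cc(OCc3ccccc3)c12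
F7 | step 11 | 5,7-bis(benzyloxy)-2-[4-({5-(benzyloxy)-2-[4-(benzyloxy)phenyl]-7-methoxy-4-oxo-4H-chromen-6-yl}oxy)phenyl]-4H-chromen-4-one | COc1cc2oc(-c3ccc(OCc4ccccc4)cc3)cc(=O)c2c(OCc2ccccc2)c1Oc1ccc(-c2cc(=O)c3c(OCc4ccccc4)cc(OCc4ccccc4)cc3o2)cc1
F8 | step 6 | 2-(4-bromophenoxy)-1-methoxy-1,3-bis(trimethylsilyloxy)buta-1,3-diene | C=C(O[Si](C)(C)C)C(Oc1ccc(Br)cc1)=C(OC)O[Si](C)(C)C
F9 | step 6 | 2-[4-(benzyloxy)phenyl]-6-(4-bromophenoxy)-5,7-dihydroxy-4H-chromen-4-one | Oc1cc2oc(-c3ccc(OCc4ccccc4)cc3)cc(=O)c2c(O)c1Oc1ccc(Br)cc1
F0 | step 12 | none | none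
A1 | alternative 1 | protected isocryptomerin (5-OMe and 4'-OBn on the methoxyflavone unit, 5,7-di-OBn on the dihydroxyflavone unit) | COc1cc2oc(-c3ccc(OCc4ccccc4)cc3)cc(=O)c2c(OC)c1Oc1ccc(-c2cc(=O)c3c(OCc4ccccc4)cc(OCc4ccccc4)cc3o2)cc1
A2 | alternative 1 | 3-[4-({2-[4-(benzyloxy)phenyl]-5,7-dimethoxy-4-oxo-4H-chromen-6-yl}oxy)phenyl]prop-2-ynoic acid | COc1cc2oc(-c3ccc(OCc4ccccc4)cc3)cc(=O)c2c(OC)c1Oc1ccc(C#CC(=O)O)cc1
A3 | alternative 1 | 3,5-bis(benzyloxy)-2-(trimethylsilyl)phenyl trifluoromethanesulfonate | C[Si](C)(C)c1c(OCc2ccccc2)cc(OCc2ccccc2)cc1OS(=O)(=O)C(F)(F)F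
A4 | alternative 2 | bis(1,3-diketone) with two free ortho phenols | O=C(CC(=O)c1ccc(OCc2ccccc2)cc1)c1c(O)cc(OC)c(Oc2ccc(C(=O)CC(=O)c3c(O)cc(OCc4ccccc4)cc3OCc3ccccc3)cc2)c1OC
A5 | alternative 2 | bis(aryl ester) with two ortho-acetyl groups | CC(=O)c1c(OC(=O)c2ccc(OCc3ccccc3)cc2)cc(OC)c(Oc2ccc(C(=O)Oc3cc(OCc4ccccc4)cc(OCc4ccccc4)c3C(C)=O)cc2)c1OC
A6 | alternative 3 | isocryptomerin 5-O-methyl 4'-O-benzyl ether | COc1cc2oc(-c3ccc(OCc4ccccc4)cc3)cc(=O)c2c(OC)c1Oc1ccc(-c2cc(=O)c3c(O)cc(O)cc3o2)cc1
A7 | alternative 3 | methyl 4-{6-[4-({2-[4-(benzyloxy)phenyl]-5,7-dimethoxy-4-oxo-4H-chromen-6-yl}oxy)phenyl]-4-oxo-4H-pyran-2-yl}-3-oxobutanoate | COC(=O)CC(=O)Cc1cc(=O)cc(-c2ccc(Oc3c(OC)cc4oc(-c5ccc(OCc6ccccc6)cc5)cc(=O)c4c3OC)cc2)o1
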